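The cyclohexene ring of the bicyclo[2.2.2]octene (terpene carbons primed, numbered as in α-phellandrene; C6/C7 are the lactone α/β carbons), C1′–C2′(Me)=C3′–C4′–C6–C7, is grown from a cyclobutane. In 12 (ring C1′, C2′, C6, C7) the Lewis-acid-activated lactone lets C6 leave the tertiary allylic C2′ as an enolate and rejoin the allyl cation at C4′. This formal 1,3-shift enlarges the four-membered ring by two atoms, closes the bicycle and sets C4′ and C6; it exploits that the C4′–C6 bond is both α to the C5 carbonyl and allylic. Cyclobutane 12 comes from a sensitised [2+2] photocycloaddition of (+)-altholactone, made in five steps from cinnamaldehyde, with (R)-α-phellandrene.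

Key step: step 7

Remark on locants: the furopyranone is numbered as in altholactone (O1, C2-Ph, C3-OH, C3a, O4, C5=O, C6, C7, C7a); the terpene carbons are numbered as in α-phellandrene (C1′H, C2′-CH3, C3′H, C4′H, C5′-isopropyl, C6′H2).
Remark on the target: its heterocyclic half has the (2R,3R,3aS,7aS) configuration of (+)-altholactone; the carbocyclic half is the endo adduct on the convex lactone face with (R)-α-phellandrene, isopropyl syn to the alkene bridge.
Assumption: 12 is drawn as the cis,anti,cis isomer; its epimers at C2′ and C6 would serve equally, because step 7 breaks the C6–C2′ bond and resets both centres.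
Assumption: (+)-Ipc2BOMe is the reagent made from (−)-α-pinene, and the Shi ketone used is the L-fructose-series enantiomer (from L-sorbose); both, like allyl methoxymethyl ether, are taken as purchasable.

Step 1
Reactants: 1 (E)-cinnamaldehyde; 2 allyl methoxymethyl ether
Product: 6 (1E,3S,4S)-4-(methoxymethoxy)-1-phenylhexa-1,5-dien-3-ol, via allyllithium 3 (not isolated), via allylborane 4 (not isolated), via borinate 5 (not isolated)
Conditions: 2, sec-BuLi, THF, −78 °C; (+)-Ipc2BOMe; BF3·OEt2; then 1, −78 °C; NaOH, H2O2, 0 °C to rt
Reagents that add atoms: none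
Why: Brown asymmetric γ-alkoxyallylboration, in which the (Z)-alkoxyallylborane adds 1,2 to the enal through a closed chair transition state, so that the Z geometry gives the syn 3,4-dioxygen pattern and the isopinocampheyl groups from (−)-α-pinene select the aldehyde face that leads to the (3S) carbinol.

Step 2
Reactants: 6 (1E,3S,4S)-4-(methoxymethoxy)-1-phenylhexa-1,5-dien-3-ol
Product: 7 (1R,2S)-2-(methoxymethoxy)-1-[(2S,3S)-3-phenyloxiran-2-yl]but-3-en-1-ol
Conditions: L-fructose-derived Shi ketone (30 mol %), KHSO5 (Oxone, 2KHSO5·KHSO4·K2SO4), K2CO3, Bu4NHSO4, MeCN/CH2(OMe)2, aq Na2B4O7 buffer, pH 10.5, 0 °C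
Reagents that add atoms: potassium peroxymonosulfate, [K+].[O-]S(=O)(=O)OO
Why: Shi asymmetric epoxidation, in which the chiral dioxirane (the D-fructose ketone gives (R,R)-epoxides of trans-alkenes, so its enantiomer gives (S,S)) oxidises the trans-styryl alkene under catalyst control to the threo epoxy alcohol, while the monosubstituted vinyl group is inert to this dioxirane.

Step 3
Reactants: 7 (1R,2S)-2-(methoxymethoxy)-1-[(2S,3S)-3-phenyloxiran-2-yl]but-3-en-1-ol
Product: 8 (1R,2S)-2-(methoxymethoxy)-1-[(2R,3S)-3-phenyloxiran-2-yl]but-3-en-1-yl prop-2-enoate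
Conditions: CH2=CHCOCl, iPr2NEt, CH2Cl2, −20 to 0 °C
Reagents that add atoms: acryloyl chloride, C=CC(=O)Cl
Why: O-acylation of the secondary alcohol by an acid chloride installs the acrylate for metathesis without touching a stereocentre (the descriptor of the oxirane carbon changes only through the priority rules).

Step 4
Reactants: 8 (1R,2S)-2-(methoxymethoxy)-1-[(2R,3S)-3-phenyloxiran-2-yl]but-3-en-1-yl prop-2-enoate
Product: 9 (5S,6R)-5-(methoxymethoxy)-6-[(2R,3S)-3-phenyloxiran-2-yl]-5,6-dihydro-2H-pyran-2-one
Conditions: second-generation Grubbs catalyst RuCl2(=CHPh)(H2IMes)(PCy3) (5 mol %), CH2Cl2, 40 °C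
Reagents that add atoms: none
Why: Ring-closing metathesis of the acrylate with the terminal vinyl group should give the six-membered (Z)-enoate lactone with loss of ethene; the styrene has already been converted to the epoxide, so no second alkene competes and no stereocentre is touched.

Step 5
Reactants: 9 (5S,6R)-5-(methoxymethoxy)-6-[(2R,3S)-3-phenyloxiran-2-yl]-5,6-dihydro-2H-pyran-2-one
Product: 10 (+)-altholactone, (2R,3R,3aS,7aS)-3-hydroxy-2-phenyl-2,3,3a,7a-tetrahydro-5H-furo[3,2-b]pyran-5-one
Conditions: BF3·OEt2 (0.3 equiv), MeOH (2 equiv), CH2Cl2, −30 to 0 °C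
Reagents that add atoms: none
Why: Acid-activated 5-endo epoxide opening, in which the cis-disposed methoxymethyl ether oxygen attacks the benzylic carbon with inversion (intramolecular SN2) and the resulting oxonium ion hands its methoxymethyl group to methanol, so that C2 becomes (R) from the (S)-epoxide carbon while C3, C3a and C7a are carried over unchanged.

Step 6
Reactants: 10 (+)-altholactone; 11 (R)-(−)-α-phellandrene
Product: 12 cis,anti,cis-cyclobutane photoadduct (new bonds C7–C1′ and C6–C2′)
Conditions: thioxanthone (10 mol %), 405 nm LEDs, degassed CH2Cl2, −20 °C, 11 (5 equiv) added in portions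
Reagents that add atoms: none
Why: Triplet-sensitised diene–alkene [2+2] photocycloaddition, in which thioxanthone (triplet energy about 65 kcal/mol) transfers energy only to the diene, whose triplet should add through its unhindered terminus C1′, anti to the C5′ isopropyl group, to the β-carbon C7 on the convex lactone face opposite the tetrahydrofuran ring, and the allyl/α-acyl 1,4-biradical then closes at C2′.

Step 7
Reactants: 12 cis,anti,cis-cyclobutane photoadduct
Product: 15 target lactone CNP0249919.1, via cyclobutane aluminium alkoxide 13 (not isolated), via ring-expanded aluminium alkoxide 14 (not isolated)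
Conditions: Me2AlCl (2.5 equiv), CH2Cl2, −78 to −20 °C; aq potassium sodium tartrate (KNaC4H4O6)
Reagents that add atoms: none
Why: Me2AlCl first turns the free hydroxyl into its aluminium alkoxide and a second equivalent binds the lactone carbonyl, so that the strained C6–C2′ bond ionises to a zwitterion (aluminium lactone enolate at C6, trialkyl-substituted allyl cation C2′–C3′–C4′) held together by the intact C7–C1′ bond, and recombination at C4′ completes a formal suprafacial 1,3-shift that enlarges the cyclobutane (C1′, C2′, C6, C7) to the cyclohexene (C1′, C2′, C3′, C4′, C6, C7) with relief of four-ring strain. The closest known reaction types are the Lewis-acid-promoted 1,3-shifts of acceptor-substituted vinylcyclopropanes and vinylcyclobutanes through such zwitterions and the thermal vinylcyclobutane–cyclohexene rearrangement of bicyclo[4.2.0]oct-2-enes to bicyclo[2.2.2]oct-2-enes. The new C6–C4′ bond closes two six-membered rings at once, the cyclohexene (6-endo with respect to the allyl cation, enolate carbon as nucleophile) and the saturated ring through C5′ and C6′ (6-exo), through the same boat-like geometry as a Diels–Alder transition state. The two new stereocentres C4′ and C6 are fixed by the tether: C6 can reach C4′ only on the ring face that already carries C7 (anti to isopropyl) and the lactone can only be cis-fused to the two-carbon bridge, so C1′ and C7 from step 6 dictate the endo, anti result. The step needs closure at C4′ to win over return to the cyclobutane, proton loss from the cation and acid-induced shifts of the product alkene; closure at C4′ is the thermodynamic sink, and Me2AlCl is chosen because its Al–CH3 bonds scavenge protons.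

Compound list
1 | (E)-cinnamaldehyde | O=C/C=C/c1ccccc1 | starting material
2 | allyl methoxymethyl ether, 3-(methoxymethoxy)prop-1-ene | C=CCOCOC | starting material
3 | (Z)-3-(methoxymethoxy)allyllithium | [Li]C/C=C\OCOC | intermediate (not isolated)
4 | [(Z)-3-(methoxymethoxy)allyl]diisopinocampheylborane, isopinocampheyl groups from (−)-α-pinene | COCO/C=C\CB([C@H]1C[C@H]2C[C@@H]([C@@H]1C)C2(C)C)[C@H]1C[C@H]2C[C@@H]([C@@H]1C)C2(C)C | intermediate (not isolated)
5 | diisopinocampheylborinate ester of 6 | C=C[C@H](OCOC)[C@@H](OB([C@H]1C[C@H]2C[C@@H]([C@@H]1C)C2(C)C)[C@H]1C[C@H]2C[C@@H]([C@@H]1C)C2(C)C)/C=C/c1ccccc1 | intermediate (not isolated)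
6 | (1E,3S,4S)-4-(methoxymethoxy)-1-phenylhexa-1,5-dien-3-ol | C=C[C@H](OCOC)[C@@H](O)/C=C/c1ccccc1 | intermediate
7 | (1R,2S)-2-(methoxymethoxy)-1-[(2S,3S)-3-phenyloxiran-2-yl]but-3-en-1-ol | C=C[C@H](OCOC)[C@@H](O)[C@@H]1O[C@H]1c1ccccc1 | intermediate
8 | (1R,2S)-2-(methoxymethoxy)-1-[(2R,3S)-3-phenyloxiran-2-yl]but-3-en-1-yl prop-2-enoate | C=C[C@H](OCOC)[C@@H](OC(=O)C=C)[C@@H]1O[C@H]1c1ccccc1 | intermediate
9 | (5S,6R)-5-(methoxymethoxy)-6-[(2R,3S)-3-phenyloxiran-2-yl]-5,6-dihydro-2H-pyran-2-one | O=C1O[C@@H]([C@@H]2O[C@H]2c2ccccc2)[C@@H](OCOC)C=C1 | intermediate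
10 | (+)-altholactone, (2R,3R,3aS,7aS)-3-hydroxy-2-phenyl-2,3,3a,7a-tetrahydro-5H-furo[3,2-b]pyran-5-one | O=C1O[C@H]2[C@H](O)[C@@H](c3ccccc3)O[C@H]2C=C1 | intermediate
11 | (R)-(−)-α-phellandrene, (5R)-2-methyl-5-(propan-2-yl)cyclohexa-1,3-diene | CC1=CC[C@@H](C=C1)C(C)C | starting material
12 | cyclobutane photoadduct: cyclobutane C1′–C2′–C6–C7 cis-fused to the terpene cyclohexene (C2′ quaternary, CH3 cis to H1′, C3′=C4′ kept) and cis-fused to the altholactone pyranone (H6 cis to H7), H1′ trans to H7, C7–C1′ bond anti to isopropyl and on the pyranone face opposite the tetrahydrofuran | C[C@@]12C=C[C@@H](C(C)C)C[C@@H]1[C@@H]3[C@H]2C(=O)O[C@H]4[C@H](O)[C@@H](c5ccccc5)O[C@H]43 | intermediate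
13 | chloro(methyl)aluminium alkoxide of 12 (at O3) | C[C@@]12C=C[C@@H](C(C)C)C[C@@H]1[C@@H]3[C@H]2C(=O)O[C@H]4[C@H](O[Al](C)Cl)[C@@H](c5ccccc5)O[C@H]43 | intermediate (not isolated)
14 | chloro(methyl)aluminium alkoxide of 15 (at O3) | CC1=C[C@@H]2[C@@H]3C(=O)O[C@H]4[C@H](O[Al](C)Cl)[C@@H](c5ccccc5)O[C@H]4[C@@H]3[C@H]1C[C@@H]2C(C)C | intermediate (not isolated)
15 | target CNP0249919.1: altholactone unit whose C6 and C7 form one bridge of a bicyclo[2.2.2]octene with C1′–C6′ (bonds C7–C1′ and C6–C4′, C2′(CH3)=C3′, C5′-isopropyl syn to the alkene bridge, lactone C5 and C7a syn to the alkene bridge, bicycle on the pyranone face opposite the tetrahydrofuran) | CC1=C[C@@H]2[C@@H]3C(=O)O[C@H]4[C@H](O)[C@@H](c5ccccc5)O[C@H]4[C@@H]3[C@H]1C[C@@H]2C(C)C | target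

Total step count: 7. Longest linear sequence: 7 steps (from cinnamaldehyde 1 to 15).

Steps most likely to fail

Step 7. After ionisation of the C6–C2′ bond, the allyl cation may lose a proton or the zwitterion may fragment into its two halves faster than the enolate carbon closes onto C4′. Alternatively, the bond may not ionise below the temperature at which the Lewis acid attacks the lactone or the benzylic ether. The fallback replaces Lewis-acid heterolysis by reagent-free homolysis and makes no new compound (F0). It sets out from 12, which would be heated without additive (degassed o-dichlorobenzene with a trace of BHT, sealed tube or microwave, 180–200 °C). The C6–C2′ bond, weakened by ring strain, the tertiary allyl radical and the α-acyl radical, should break to a 1,4-diradical that recloses at C4′. This is the classical thermal vinylcyclobutane–cyclohexene rearrangement of a bicyclo[4.2.0]oct-2-ene to a bicyclo[2.2.2]oct-2-ene, and it comes back to the route at 15.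

Step 6. Dimerisation of the diene triplet may outrun its addition to the lactone, and the lactone may be attacked by the diene face syn to isopropyl or by the hindered terminus C4′. The fallback inverts the roles and excites an enone instead of the diene; it sets out from 10 and comes back at 12. Silylation (TBSCl, imidazole, DMF) would give altholactone tert-butyldimethylsilyl ether F1. (S)-Carvotanacetone F2 would be made by hydrogenating commercial (S)-(+)-carvone (H2, RhCl(PPh3)3). Irradiation of F2 at 350 nm with F1 (CH2Cl2, −40 °C) is expected to give the head-to-head enone–alkene photoadduct, cyclobutane ketone F3, because the carbonyl-bearing carbon of an electron-poor alkene joins the enone α-carbon. Enolisation can only occur toward C4′, since C2′ is quaternary, so KN(SiMe3)2 and PhNTf2 should give enol triflate F4. Reduction with Pd(OAc)2, PPh3, Et3N and HCO2H would give silylated cyclobutane F5, and HF·pyridine would then release 12.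

Step 2. The catalyst may not control the alkene face well enough on a substrate with a free allylic hydroxyl, the epoxy alcohol may undergo Payne rearrangement at pH 10.5, or the ketone may decompose before conversion is complete. The fallback installs the epoxide before the carbon–carbon bond; it sets out from 1 and comes back at 7. Organocatalytic epoxidation of 1 (aq H2O2, (R)-2-{bis[3,5-bis(trifluoromethyl)phenyl](trimethylsilyloxy)methyl}pyrrolidine, CH2Cl2) should give (2R,3S)-3-phenyloxirane-2-carbaldehyde F6. Addition of allylborane 4, generated as in step 1, at −78 °C would give epoxy borinate F7, which NaOH/H2O2 would oxidise to 7. This pairing is the mismatched one, so reagent control by the isopinocampheyl groups must override the aldehyde's own preference for the erythro epoxy alcohol.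

Further compounds
F0 | step 7 | none | none
F1 | step 6 | altholactone tert-butyldimethylsilyl ether | O=C1O[C@H]2[C@H](O[Si](C)(C)C(C)(C)C)[C@@H](c3ccccc3)O[C@H]2C=C1
F2 | step 6 | (S)-carvotanacetone, (5S)-2-methyl-5-(propan-2-yl)cyclohex-2-en-1-one | CC1=CC[C@H](C(C)C)CC1=O
F3 | step 6 | cyclobutane ketone (C3′ ketone analogue of silylated 12) | C[C@@]12C(=O)C[C@@H](C(C)C)C[C@@H]1[C@@H]3[C@H]2C(=O)O[C@H]4[C@H](O[Si](C)(C)C(C)(C)C)[C@@H](c5ccccc5)O[C@H]43
F4 | step 6 | enol triflate (C3′(OTf)=C4′) | C[C@@]12C(OS(=O)(=O)C(F)(F)F)=C[C@@H](C(C)C)C[C@@H]1[C@@H]3[C@H]2C(=O)O[C@H]4[C@H](O[Si](C)(C)C(C)(C)C)[C@@H](c5ccccc5)O[C@H]43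
F5 | step 6 | silylated cyclobutane (tert-butyldimethylsilyl ether of 12) | C[C@@]12C=C[C@@H](C(C)C)C[C@@H]1[C@@H]3[C@H]2C(=O)O[C@H]4[C@H](O[Si](C)(C)C(C)(C)C)[C@@H](c5ccccc5)O[C@H]43
F6 | step 2 | (2R,3S)-3-phenyloxirane-2-carbaldehyde | O=C[C@@H]1O[C@H]1c1ccccc1
F7 | step 2 | epoxy borinate (diisopinocampheylborinate ester of 7) | C=C[C@H](OCOC)[C@@H](OB([C@H]1C[C@H]2C[C@@H]([C@@H]1C)C2(C)C)[C@H]1C[C@H]2C[C@@H]([C@@H]1C)C2(C)C)[C@@H]1O[C@H]1c1ccccc1
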